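**Strategy.** The cyclohexene is cut across two opposite ring bonds, CH2–C(CH3)= and CH(aroyl)–CH(aryl), into a C(CH3)=CH–CH(aryl) allyl unit and a CH2–CH(aryl)–CH(aroyl) unit. The latter is stored in a prochiral 1,3-diarylcyclobutanol. In one flask, palladium-catalysed enantioselective C–C cleavage couples the liberated ring CH2 with a 2-triflyloxy-1,3-diene, and acid then converts the ortho-hydroxyaryl diene into a vinyl o-quinone methide onto which the new ketone enol closes. The step exploits the phenol ortho to the benzylic ring carbon on the acyl-resorcinol ring and the 1,3-relationship of the ring CH2 and the aroyl α-carbon.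

Key step: step 12

Remark: the THP acetal carbon is racemic throughout (the group is lost in step 12), and the antipode of the ligand is taken in step 12 if the sense of C–C cleavage proves opposite to that needed for the (S) centre.

Step 1
Reactants: 1 1-(2,4-dihydroxyphenyl)ethan-1-one
Product: 2 1-(2,4-dihydroxy-3-iodophenyl)ethan-1-one
Conditions: I2, HIO3, EtOH–H2O, 40 °C
Reagents that add atoms: iodine, II; iodic acid, O[I](=O)=O
Why: Electrophilic aromatic iodination should go to C3, the position activated by both hydroxyl groups and ortho to the chelated 2-OH.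

Step 2
Reactants: 2 1-(2,4-dihydroxy-3-iodophenyl)ethan-1-one
Product: 3 1-[2-hydroxy-3-iodo-4-(oxan-2-yloxy)phenyl]ethan-1-one
Conditions: 3,4-dihydro-2H-pyran, PPTS, CH2Cl2, rt
Reagents that add atoms: 3,4-dihydro-2H-pyran, C1=COCCC1
Why: Acid-catalysed tetrahydropyranylation (acetal formation) should take only the 4-OH, because the 2-OH is held in a hydrogen bond to the ketone.

Step 3
Reactants: 3 1-[2-hydroxy-3-iodo-4-(oxan-2-yloxy)phenyl]ethan-1-one
Product: 4 1-[3-iodo-2-(methoxymethoxy)-4-(oxan-2-yloxy)phenyl]ethan-1-one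
Conditions: NaH, MOMCl, DMF, 0 °C to rt
Reagents that add atoms: chloromethyl methyl ether, COCCl
Why: Williamson O-alkylation of the sodium phenoxide caps the chelated phenol while the base-stable THP acetal is untouched.

Step 4
Reactants: 5 2,4-dihydroxybenzaldehyde
Product: 6 2,4-bis(methoxymethoxy)benzaldehyde
Conditions: NaH, MOMCl, DMF, 0 °C to rt
Reagents that add atoms: chloromethyl methyl ether, COCCl
Why: Double Williamson O-alkylation (MOM ether formation) protects both phenols.

Step 5
Reactants: 4 1-[3-iodo-2-(methoxymethoxy)-4-(oxan-2-yloxy)phenyl]ethan-1-one; 6 2,4-bis(methoxymethoxy)benzaldehyde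
Product: 7 (E)-3-[2,4-bis(methoxymethoxy)phenyl]-1-[3-iodo-2-(methoxymethoxy)-4-(oxan-2-yloxy)phenyl]prop-2-en-1-one
Conditions: KOH, EtOH, rt
Reagents that add atoms: none
Why: Claisen–Schmidt aldol condensation of the methyl ketone with the non-enolisable aldehyde should give the (E)-chalcone by E1cB dehydration, the acetals and the aryl iodide being base-stable.

Step 6
Reactants: 7 (E)-3-[2,4-bis(methoxymethoxy)phenyl]-1-[3-iodo-2-(methoxymethoxy)-4-(oxan-2-yloxy)phenyl]prop-2-en-1-one; 8 but-3-en-2-one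
Product: 9 (E)-4-{3-[(E)-3-[2,4-bis(methoxymethoxy)phenyl]prop-2-enoyl]-2-(methoxymethoxy)-6-(oxan-2-yloxy)phenyl}but-3-en-2-one
Conditions: Pd(OAc)2 (10 mol %), n-Bu4NCl, NaHCO3, DMF, 80 °C
Reagents that add atoms: none
Why: Mizoroki–Heck reaction of the aryl iodide with the electron-poor alkene under ligand-free phase-transfer conditions should give the (E)-enone by syn insertion and syn β-hydride elimination.

Step 7
Reactants: 9 (E)-4-{3-[(E)-3-[2,4-bis(methoxymethoxy)phenyl]prop-2-enoyl]-2-(methoxymethoxy)-6-(oxan-2-yloxy)phenyl}but-3-en-2-one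
Product: 10 (E)-4-{3-[(E)-3-[2,4-bis(methoxymethoxy)phenyl]prop-2-enoyl]-2-(methoxymethoxy)-6-(oxan-2-yloxy)phenyl}buta-1,3-dien-2-yl trifluoromethanesulfonate
Conditions: KHMDS, PhNTf2, THF, −78 °C
Reagents that add atoms: N-phenylbis(trifluoromethanesulfonimide), O=S(=O)(N(c1ccccc1)S(=O)(=O)C(F)(F)F)C(F)(F)F
Why: Enol triflate formation is site-specific because the methyl ketone is the only enolisable carbonyl (the chalcone ketone has no α-hydrogen), so O-triflation of its cross-conjugated dienolate gives the 2-triflyloxy-1,3-diene.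

Step 8
Reactants: 6 2,4-bis(methoxymethoxy)benzaldehyde; 11 methyltriphenylphosphonium bromide
Product: 12 1-ethenyl-2,4-bis(methoxymethoxy)benzene
Conditions: KOtBu, THF, 0 °C to rt
Reagents that add atoms: none
Why: Wittig methylenation converts the aldehyde into the styrene.

Step 9
Reactants: 12 1-ethenyl-2,4-bis(methoxymethoxy)benzene; 13 N,N-dimethylacetamide
Product: 14 3-[2,4-bis(methoxymethoxy)phenyl]cyclobutan-1-one
Conditions: Tf2O, 2,4,6-collidine, ClCH2CH2Cl, 0 to 80 °C; then aq NaHCO3
Reagents that add atoms: water, O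
Why: Keteniminium [2+2] cycloaddition with the electron-rich styrene should be regioselective for the 3-aryl cyclobutaniminium salt, which hydrolyses to the cyclobutanone.

Step 10
Reactants: 15 4-bromobenzene-1,3-diol
Product: 16 1-bromo-2,4-bis(methoxymethoxy)benzene
Conditions: NaH, MOMCl, DMF, 0 °C to rt
Reagents that add atoms: chloromethyl methyl ether, COCCl
Why: Double Williamson O-alkylation (MOM ether formation) protects both phenols before metalation.

Step 11
Reactants: 16 1-bromo-2,4-bis(methoxymethoxy)benzene; 14 3-[2,4-bis(methoxymethoxy)phenyl]cyclobutan-1-one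
Product: 17 1,3-bis[2,4-bis(methoxymethoxy)phenyl]cyclobutan-1-ol (hydroxyl cis to the 3-aryl group, achiral)
Conditions: n-BuLi, THF, −78 °C; then 14, −78 to 0 °C
Reagents that add atoms: none
Why: Bromine–lithium exchange and 1,2-addition of the aryllithium to the ketone from the face anti to the 3-aryl group should give the alcohol with hydroxyl cis to that group.

Step 12
Reactants: 17 1,3-bis[2,4-bis(methoxymethoxy)phenyl]cyclobutan-1-ol (hydroxyl cis to the 3-aryl group, achiral); 10 (E)-4-{3-[(E)-3-[2,4-bis(methoxymethoxy)phenyl]prop-2-enoyl]-2-(methoxymethoxy)-6-(oxan-2-yloxy)phenyl}buta-1,3-dien-2-yl trifluoromethanesulfonate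
Product: 20 (E)-1-{3-[(1S,5S,6R)-6-[2,4-bis(methoxymethoxy)benzoyl]-5-[2,4-bis(methoxymethoxy)phenyl]-3-methylcyclohex-2-en-1-yl]-4-hydroxy-2-(methoxymethoxy)phenyl}-3-[2,4-bis(methoxymethoxy)phenyl]prop-2-en-1-one, via dienyl ketone 18 (not isolated), via free phenol 19 (not isolated)
Conditions: Pd(OAc)2 (5 mol %), (R)-N,N-dimethyl-1-[(S)-2-(diphenylphosphino)ferrocenyl]ethylamine (10 mol %), Cs2CO3, toluene, 60 °C; filtration through Celite; then (PhO)2P(O)OH, MeOH, toluene, 50 °C, one flask
Reagents that add atoms: none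
Why: Proposed new method: The alkoxide of 17 binds the alkenyl-palladium species formed from 10 by oxidative addition to zerovalent palladium, enantiotopos-selective β-carbon elimination opens the four-membered ring to a primary alkyl-palladium ketone, and reductive elimination joins the ring CH2 to the diene carbon that becomes the C-methyl alkene carbon (18); the closest known reaction is the asymmetric arylation and alkenylation of tert-cyclobutanols by C–C cleavage. Diphenyl phosphate then removes the THP acetal (19) and protonates the diene at its CH2 terminus to the vinyl o-quinone methide (in equilibrium with its 2H-chromene), and the enol of the aryl ketone adds to the benzylic carbon, as in acid-induced captures of o-quinone methides by enols and the cyclisation of terpenyl 2H-chromenes. The cyclohexene closes in a 6-(enolexo)-exo-trig mode onto the exocyclic quinone methide carbon, and the hemiketal of the oxa-[4+2] pathway opens to ketone and phenol. The (S) centre carrying the dihydroxyphenyl-type ring is set by the chiral P,N ligand in the C–C cleavage, and the two new centres should follow from it through a chair-like, cis-fused (endo) transition state with that aryl group equatorial and the enol placed to avoid A(1,3) strain, which puts the aroyl group trans to it and cis to the acyl-resorcinol ring (the aroyl-bearing centre is also the thermodynamically preferred epimer). The step needs reductive elimination to outrun β-hydride elimination, which rests on the ligand, and enol attack at the benzylic rather than the tertiary terminus, which is secured by ring size (six against four) and by the single free ortho-hydroxyl that forms the quinone methide.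

Step 13
Reactants: 20 (E)-1-{3-[(1S,5S,6R)-6-[2,4-bis(methoxymethoxy)benzoyl]-5-[2,4-bis(methoxymethoxy)phenyl]-3-methylcyclohex-2-en-1-yl]-4-hydroxy-2-(methoxymethoxy)phenyl}-3-[2,4-bis(methoxymethoxy)phenyl]prop-2-en-1-one
Product: 21 (E)-1-{3-[(1S,5S,6R)-6-(2,4-dihydroxybenzoyl)-5-(2,4-dihydroxyphenyl)-3-methylcyclohex-2-en-1-yl]-2,4-dihydroxyphenyl}-3-(2,4-dihydroxyphenyl)prop-2-en-1-one
Conditions: HCl (3 M aq), MeOH–THF, 40 °C
Reagents that add atoms: none
Why: Acid-catalysed acetal exchange (methanolysis) should remove the seven MOM ethers as dimethoxymethane without touching a stereocentre, the aroyl-bearing centre already being the preferred epimer.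

**Compound list**

1 | 1-(2,4-dihydroxyphenyl)ethan-1-one | CC(=O)c1ccc(O)cc1O | starting material
2 | 1-(2,4-dihydroxy-3-iodophenyl)ethan-1-one | CC(=O)c1ccc(O)c(I)c1O | intermediate
3 | 1-[2-hydroxy-3-iodo-4-(oxan-2-yloxy)phenyl]ethan-1-one (racemic at the acetal carbon) | CC(=O)c1ccc(OC2CCCCO2)c(I)c1O | intermediate
4 | 1-[3-iodo-2-(methoxymethoxy)-4-(oxan-2-yloxy)phenyl]ethan-1-one | CC(=O)c1ccc(OC2CCCCO2)c(I)c1OCOC | intermediate
5 | 2,4-dihydroxybenzaldehyde | O=Cc1ccc(O)cc1O | starting material
6 | 2,4-bis(methoxymethoxy)benzaldehyde | O=Cc1ccc(OCOC)cc1OCOC | intermediate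
7 | (E)-3-[2,4-bis(methoxymethoxy)phenyl]-1-[3-iodo-2-(methoxymethoxy)-4-(oxan-2-yloxy)phenyl]prop-2-en-1-one | O=C(/C=C/c1ccc(OCOC)cc1OCOC)c1ccc(OC2CCCCO2)c(I)c1OCOC | intermediate
8 | but-3-en-2-one | CC(=O)C=C | starting material
9 | (E)-4-{3-[(E)-3-[2,4-bis(methoxymethoxy)phenyl]prop-2-enoyl]-2-(methoxymethoxy)-6-(oxan-2-yloxy)phenyl}but-3-en-2-one | CC(=O)/C=C/c1c(OC2CCCCO2)ccc(C(=O)/C=C/c2ccc(OCOC)cc2OCOC)c1OCOC | intermediate
10 | (E)-4-{3-[(E)-3-[2,4-bis(methoxymethoxy)phenyl]prop-2-enoyl]-2-(methoxymethoxy)-6-(oxan-2-yloxy)phenyl}buta-1,3-dien-2-yl trifluoromethanesulfonate | C=C(OS(=O)(=O)C(F)(F)F)/C=C/c1c(OC2CCCCO2)ccc(C(=O)/C=C/c2ccc(OCOC)cc2OCOC)c1OCOC | intermediate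
11 | methyltriphenylphosphonium bromide | C[P+](c1ccccc1)(c1ccccc1)c1ccccc1.[Br-] | starting material
12 | 1-ethenyl-2,4-bis(methoxymethoxy)benzene | C=Cc1ccc(OCOC)cc1OCOC | intermediate
13 | N,N-dimethylacetamide | CC(=O)N(C)C | starting material
14 | 3-[2,4-bis(methoxymethoxy)phenyl]cyclobutan-1-one | O=C1CC(c2ccc(OCOC)cc2OCOC)C1 | intermediate
15 | 4-bromobenzene-1,3-diol | Oc1ccc(Br)c(O)c1 | starting material
16 | 1-bromo-2,4-bis(methoxymethoxy)benzene | COCOc1ccc(Br)c(OCOC)c1 | intermediate
17 | 1,3-bis[2,4-bis(methoxymethoxy)phenyl]cyclobutan-1-ol (hydroxyl cis to the 3-aryl group, achiral) | O[C@@]1(c2ccc(OCOC)cc2OCOC)C[C@@H](c2ccc(OCOC)cc2OCOC)C1 | intermediate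
18 | (3S,6E)-1,3-bis[2,4-bis(methoxymethoxy)phenyl]-7-{3-[(E)-3-[2,4-bis(methoxymethoxy)phenyl]prop-2-enoyl]-2-(methoxymethoxy)-6-(oxan-2-yloxy)phenyl}-5-methylidenehept-6-en-1-one | O=C(c1ccc(OCOC)cc1OCOC)C[C@@H](c1ccc(OCOC)cc1OCOC)CC(=C)/C=C/c1c(OC2CCCCO2)ccc(C(=O)/C=C/c2ccc(OCOC)cc2OCOC)c1OCOC | intermediate (not isolated)
19 | (3S,6E)-1,3-bis[2,4-bis(methoxymethoxy)phenyl]-7-{3-[(E)-3-[2,4-bis(methoxymethoxy)phenyl]prop-2-enoyl]-6-hydroxy-2-(methoxymethoxy)phenyl}-5-methylidenehept-6-en-1-one | O=C(c1ccc(OCOC)cc1OCOC)C[C@@H](c1ccc(OCOC)cc1OCOC)CC(=C)/C=C/c1c(O)ccc(C(=O)/C=C/c2ccc(OCOC)cc2OCOC)c1OCOC | intermediate (not isolated)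
20 | (E)-1-{3-[(1S,5S,6R)-6-[2,4-bis(methoxymethoxy)benzoyl]-5-[2,4-bis(methoxymethoxy)phenyl]-3-methylcyclohex-2-en-1-yl]-4-hydroxy-2-(methoxymethoxy)phenyl}-3-[2,4-bis(methoxymethoxy)phenyl]prop-2-en-1-one | CC1=C[C@H](c2c(O)ccc(C(=O)/C=C/c3ccc(OCOC)cc3OCOC)c2OCOC)[C@H](C(=O)c2ccc(OCOC)cc2OCOC)[C@@H](c2ccc(OCOC)cc2OCOC)C1 | intermediate
21 | (E)-1-{3-[(1S,5S,6R)-6-(2,4-dihydroxybenzoyl)-5-(2,4-dihydroxyphenyl)-3-methylcyclohex-2-en-1-yl]-2,4-dihydroxyphenyl}-3-(2,4-dihydroxyphenyl)prop-2-en-1-one | CC1=C[C@H](c2c(O)ccc(C(=O)/C=C/c3ccc(O)cc3O)c2O)[C@H](C(=O)c2ccc(O)cc2O)[C@@H](c2ccc(O)cc2O)C1 | target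

**Step count.** Total: 13 steps. Longest linear sequence: 8 steps (steps 1, 2, 3, 5, 6, 7, 12, 13).

**Steps most likely to fail**

1. Step 12 (Proposed new method). β-Hydride elimination from the alkyl-palladium intermediate, or weak discrimination between the two enantiotopic ring bonds, would erode yield and optical purity. The acid stage may also stall at the 2H-chromene or close with the wrong facial sense. The fallback separates the two events with known chemistry and sets out from cyclobutanone 14. An enantioselective Baeyer–Villiger oxidation (a Baeyer–Villiger monooxygenase of the cyclohexanone monooxygenase class, O2, NADPH recycling) gives (S)-4-[2,4-bis(methoxymethoxy)phenyl]oxolan-2-one F1. The aryllithium from 16 (n-BuLi, THF, −78 °C) opens it to the (S)-4-hydroxy ketone F2. I2, PPh3 and imidazole convert this into the (S)-4-iodo ketone F3. Zn dust with LiCl in THF gives the alkylzinc iodide F4. Negishi coupling of F4 with triflate 10 (Pd2(dba)3, SPhos, THF, 40 °C) comes back to the route at dienyl ketone 18, now isolated, so that the acid-induced ring closure to 20 can be tuned on its own.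

2. Step 13. Protic acid may trigger ketalisation of the aroyl ketone with the flanking phenols, or flavanone formation from the 2′-hydroxychalcone, while the MOM groups are cleaved. The fallback sets out from 20. TMSOTf and 2,2′-bipyridyl in CH2Cl2 at 0 °C exchange the MOM ethers for silyl ethers under aprotic conditions to give the octakis(trimethylsilyl) ether F5. Hydrolysis at neutral pH (H2O, THF) then comes back to the route at 21.

3. Step 9. Triflic species may strip MOM groups and start cationic polymerisation of the electron-rich styrene. The fallback sets out from styrene 12. Dichloroketene (Cl3CCOCl, Zn–Cu couple, Et2O) gives 3-[2,4-bis(methoxymethoxy)phenyl]-2,2-dichlorocyclobutan-1-one F6. Reductive dechlorination (Zn, AcOH, rt) comes back to the route at 14.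

Further compounds
F1 | step 12 | (S)-4-[2,4-bis(methoxymethoxy)phenyl]oxolan-2-one | O=C1C[C@@H](c2ccc(OCOC)cc2OCOC)CO1
F2 | step 12 | (S)-1,3-bis[2,4-bis(methoxymethoxy)phenyl]-4-hydroxybutan-1-one | O=C(c1ccc(OCOC)cc1OCOC)C[C@@H](c1ccc(OCOC)cc1OCOC)CO
F3 | step 12 | (S)-1,3-bis[2,4-bis(methoxymethoxy)phenyl]-4-iodobutan-1-one | O=C(c1ccc(OCOC)cc1OCOC)C[C@@H](c1ccc(OCOC)cc1OCOC)CI
F4 | step 12 | [(S)-2,4-bis[2,4-bis(methoxymethoxy)phenyl]-4-oxobutyl]zinc iodide | O=C(c1ccc(OCOC)cc1OCOC)C[C@@H](c1ccc(OCOC)cc1OCOC)C[Zn]I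
F5 | step 13 | octakis(trimethylsilyl) ether of 21 | CC1=C[C@H](c2c(O[Si](C)(C)C)ccc(C(=O)/C=C/c3ccc(O[Si](C)(C)C)cc3O[Si](C)(C)C)c2O[Si](C)(C)C)[C@H](C(=O)c2ccc(O[Si](C)(C)C)cc2O[Si](C)(C)C)[C@@H](c2ccc(O[Si](C)(C)C)cc2O[Si](C)(C)C)C1
F6 | step 9 | 3-[2,4-bis(methoxymethoxy)phenyl]-2,2-dichlorocyclobutan-1-one | O=C1CC(c2ccc(OCOC)cc2OCOC)C1(Cl)Cl
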